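**Retrosynthetic overview**
1. The phenol is unmasked last (silyl ether cleavage); the acid comes from the C1 primary alcohol by Dess–Martin then Pinnick oxidation.
2. C4–C5 is made by B-alkyl Suzuki–Miyaura coupling of an (S,E)-2-iodoalkene (fragment A) with the 9-BBN adduct of an ω-aryl-octadec-1-ene (fragment B); this fixes the E trisubstituted alkene.
3. Fragment A comes from hydrozirconation–iodination of a methyl alkyne, itself made by Corey–Fuchs homologation and methylation of a 3-silyloxy-2-methylpropanal.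
4. The C2 stereocentre comes from lipase-catalysed desymmetrising hydrolysis of prochiral 2-methylpropane-1,3-diyl dibutanoate.
5. Fragment B comes from two Li2CuCl4-catalysed Grignard couplings (4-bromophenol, 1,10-dibromodecane, 8-bromooct-1-ene). No ring is formed; the benzene ring is bought.

Assumption: the SMILES is read as (2S,3E)-22-(4-hydroxyphenyl)-2,4-dimethyldocos-3-enoic acid with an unbranched tether of 18 CH2 groups; the lipase is taken to cleave the pro-S ester arm, as recalled for this substrate class, and the ee of 3 is to be confirmed by chiral GC.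

**Route**

Step 1
Reactants: 1 2-methylpropane-1,3-diol
Product: 2 2-methylpropane-1,3-diyl dibutanoate
Conditions: butanoic anhydride (2.3 equiv), DMAP (5 mol %), pyridine, 0 °C → rt
Reagents that add atoms: butanoic anhydride, CCCC(=O)OC(=O)CCC
Why: DMAP-catalysed esterification of both primary alcohols gives the achiral, prochiral diester that the enzyme accepts.

Step 2
Reactants: 2 2-methylpropane-1,3-diyl dibutanoate
Product: 3 (2R)-3-hydroxy-2-methylpropyl butanoate
Conditions: Pseudomonas fluorescens lipase (a triacylglycerol lipase, serine-hydrolase class), 0.5 M KH2PO4/K2HPO4 buffer pH 7.0, 25 °C; stopped at ≥98 % ee of 3 by chiral GC (about 1.2 ester groups cleaved per molecule); diol 1 recovered and recycled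
Reagents that add atoms: none
Why: Enzymatic desymmetrisation (enantiotopos-selective ester hydrolysis) in which the lipase cleaves the pro-S butanoyloxymethyl arm fastest and so sets the only stereocentre as the (R)-monoester, while the minor (S)-monoester still carries its ester on the fast arm and is over-hydrolysed to diol 1, which raises the ee with conversion.

Step 3
Reactants: 3 (2R)-3-hydroxy-2-methylpropyl butanoate
Product: 4 (2S)-3-[(tert-butyldimethylsilyl)oxy]-2-methylpropyl butanoate
Conditions: TBSCl (1.1 equiv), imidazole (2 equiv), DMF, 0 °C, 1 h (3 used directly after isolation)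
Reagents that add atoms: tert-butyl(chloro)dimethylsilane (TBSCl), CC(C)(C)[Si](C)(C)Cl
Why: Silyl ether protection of the free primary alcohol under mild imidazole conditions, carried out at once so that 1,3-acyl migration cannot erode the ee (the descriptor changes only through CIP priorities).

Step 4
Reactants: 4 (2S)-3-[(tert-butyldimethylsilyl)oxy]-2-methylpropyl butanoate
Product: 5 (2S)-3-[(tert-butyldimethylsilyl)oxy]-2-methylpropan-1-ol
Conditions: i-Bu2AlH (2.5 equiv), CH2Cl2, −78 → −40 °C; aq. KNaC4H4O6 work-up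
Reagents that add atoms: none
Why: Reductive ester cleavage with i-Bu2AlH at low temperature frees the second arm without the base-induced 1,3-silyl migration that would racemise this pseudo-symmetric diol derivative.

Step 5
Reactants: 5 (2S)-3-[(tert-butyldimethylsilyl)oxy]-2-methylpropan-1-ol
Product: 6 (2R)-3-[(tert-butyldimethylsilyl)oxy]-2-methylpropanal
Conditions: Dess–Martin periodinane (1.2 equiv), pyridine (3 equiv), CH2Cl2, 0 °C → rt; silica pad, used crude at once
Reagents that add atoms: none
Why: Buffered Dess–Martin oxidation gives the α-methyl aldehyde without epimerisation, as is standard for this Roche-type aldehyde.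

Step 6
Reactants: 6 (2R)-3-[(tert-butyldimethylsilyl)oxy]-2-methylpropanal
Product: 7 tert-butyl{[(2S)-4,4-dibromo-2-methylbut-3-en-1-yl]oxy}dimethylsilane
Conditions: CBr4 (2 equiv), PPh3 (2 equiv), Zn dust (2 equiv), CH2Cl2, rt, 24 h; then 6, 0 °C → rt
Reagents that add atoms: carbon tetrabromide, BrC(Br)(Br)Br
Why: Corey–Fuchs dibromo-olefination (Wittig reaction of Ph3P=CBr2 generated with Zn) runs under nearly neutral conditions, so the α-stereocentre is untouched.

Step 7
Reactants: 7 tert-butyl{[(2S)-4,4-dibromo-2-methylbut-3-en-1-yl]oxy}dimethylsilane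
Product: 9 tert-butyldimethyl{[(2S)-2-methylpent-3-yn-1-yl]oxy}silane, via lithium acetylide 8 (not isolated)
Conditions: n-BuLi (2.2 equiv), THF, −78 °C, 1 h; then MeI (4 equiv), −78 °C → rt
Reagents that add atoms: iodomethane, CI
Why: Second stage of the Corey–Fuchs sequence (Li–Br exchange, Fritsch–Buttenberg–Wiechell rearrangement, deprotonation) followed by SN2 C-methylation of the acetylide gives the methyl alkyne without touching the propargylic stereocentre.

Step 8
Reactants: 9 tert-butyldimethyl{[(2S)-2-methylpent-3-yn-1-yl]oxy}silane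
Product: 11 tert-butyl{[(2S,3E)-4-iodo-2-methylpent-3-en-1-yl]oxy}dimethylsilane, via alkenylzirconocene chloride 10 (not isolated)
Conditions: Cp2Zr(H)Cl (2.5 equiv), THF, 50 °C, 1.5 h, dark; then I2 (2.6 equiv), THF, 0 °C
Reagents that add atoms: iodine, II
Why: Hydrozirconation–iodinolysis: syn Zr–H addition equilibrates with excess reagent to put zirconium on the less hindered methyl-bearing carbon, and iodine cleaves the C–Zr bond with retention, giving the E iodide with the methyl cis to C2.

Step 9
Reactants: 12 4-bromophenol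
Product: 13 (4-bromophenoxy)triisopropylsilane
Conditions: TIPSCl (1.1 equiv), imidazole (2 equiv), DMF, rt
Reagents that add atoms: chlorotriisopropylsilane (TIPSCl), CC(C)[Si](Cl)(C(C)C)C(C)C
Why: Silylation of the phenol gives a TIPS aryl ether that tolerates Grignard reagents, aqueous phosphate base, dilute acid and the later oxidations.

Step 10
Reactants: 13 (4-bromophenoxy)triisopropylsilane; 14 1,10-dibromodecane
Product: 16 [4-(10-bromodecyl)phenoxy]triisopropylsilane, via arylmagnesium bromide 15 (not isolated)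
Conditions: Mg turnings (I2-activated), THF, reflux; then added to 14 (4 equiv), Li2CuCl4 (3 mol %), THF, −10 °C → rt; excess 14 recovered by distillation
Reagents that add atoms: none
Why: Grignard formation and Li2CuCl4-catalysed (Kochi-type) aryl–alkyl cross-coupling, with the dibromide in excess so that mono-substitution dominates.

Step 11
Reactants: 16 [4-(10-bromodecyl)phenoxy]triisopropylsilane; 17 8-bromooct-1-ene
Product: 19 triisopropyl[4-(octadec-17-en-1-yl)phenoxy]silane, via oct-7-enylmagnesium bromide 18 (not isolated)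
Conditions: 17 (1.6 equiv), Mg turnings (I2-activated), THF, 40 °C; then 16, Li2CuCl4 (3 mol %), THF, −10 °C → rt
Reagents that add atoms: none
Why: Li2CuCl4-catalysed Kochi sp3–sp3 coupling of a primary Grignard reagent with a primary bromide joins C10 and C8 to give the C18 terminal alkene.

Step 12
Reactants: 19 triisopropyl[4-(octadec-17-en-1-yl)phenoxy]silane; 11 tert-butyl{[(2S,3E)-4-iodo-2-methylpent-3-en-1-yl]oxy}dimethylsilane
Product: 21 tert-butyl{[(2S,3E)-2,4-dimethyl-22-{4-[(triisopropylsilyl)oxy]phenyl}docos-3-en-1-yl]oxy}dimethylsilane, via B-alkyl-9-BBN adduct 20 (not isolated)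
Conditions: 19 (1.3 equiv), 9-BBN (1.4 equiv, 0.5 M in THF), rt, 4 h; then 3 M aq. K3PO4 (3 equiv), 11 (1.0 equiv), Pd(dppf)Cl2·CH2Cl2 (5 mol %; dppf = 1,1'-bis(diphenylphosphino)ferrocene), AsPh3 (5 mol %), DMF, rt, 12 h, degassed
Reagents that add atoms: none
Why: Anti-Markovnikov hydroboration with 9-BBN then B-alkyl Suzuki–Miyaura coupling, in which oxidative addition to zerovalent palladium and reductive elimination proceed with retention, so the methyl stays cis to C2 and the new chain is trans (E).

Step 13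
Reactants: 21 tert-butyl{[(2S,3E)-2,4-dimethyl-22-{4-[(triisopropylsilyl)oxy]phenyl}docos-3-en-1-yl]oxy}dimethylsilane
Product: 22 (2S,3E)-2,4-dimethyl-22-{4-[(triisopropylsilyl)oxy]phenyl}docos-3-en-1-ol
Conditions: p-TsOH·H2O (0.1 equiv), MeOH/CH2Cl2 1:1, 0 °C → rt; NaHCO3 quench
Reagents that add atoms: none
Why: Acid-catalysed methanolysis removes the primary alkyl TBS ether selectively, because aryl TIPS ethers are inert to dilute acid and the trisubstituted alkene is not protonated under these conditions.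

Step 14
Reactants: 22 (2S,3E)-2,4-dimethyl-22-{4-[(triisopropylsilyl)oxy]phenyl}docos-3-en-1-ol
Product: 23 (2S,3E)-2,4-dimethyl-22-{4-[(triisopropylsilyl)oxy]phenyl}docos-3-enal
Conditions: Dess–Martin periodinane (1.3 equiv), pyridine (4 equiv), CH2Cl2, 0 °C, 1 h; silica pad, used at once
Reagents that add atoms: none
Why: Buffered Dess–Martin oxidation gives the epimerisable β,γ-unsaturated aldehyde under neutral conditions, and immediate use prevents epimerisation at C2 or migration of the alkene into conjugation.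

Step 15
Reactants: 23 (2S,3E)-2,4-dimethyl-22-{4-[(triisopropylsilyl)oxy]phenyl}docos-3-enal
Product: 24 (2S,3E)-2,4-dimethyl-22-{4-[(triisopropylsilyl)oxy]phenyl}docos-3-enoic acid
Conditions: NaClO2 (3 equiv), NaH2PO4 (3 equiv), 2-methylbut-2-ene (20 equiv), t-BuOH/THF/H2O, 0 °C → rt
Reagents that add atoms: sodium chlorite, [Na+].[O-]Cl=O
Why: Pinnick oxidation at about pH 4 converts the aldehyde to the acid without enolisation, while the alkene scavenger traps hypochlorous acid and so protects the trisubstituted alkene and the silylated arene.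

Step 16
Reactants: 24 (2S,3E)-2,4-dimethyl-22-{4-[(triisopropylsilyl)oxy]phenyl}docos-3-enoic acid
Product: 25 (2S,3E)-22-(4-hydroxyphenyl)-2,4-dimethyldocos-3-enoic acid
Conditions: TBAF (2.5 equiv), AcOH (2.5 equiv), THF, 0 °C → rt; pH 4 citrate work-up
Reagents that add atoms: none
Why: Fluoride-induced desilylation of the aryl TIPS ether is fast and mild, and the carboxylate present resists α-deprotonation, so C2 and the β,γ-alkene position are preserved.

**Compound list**
1 | 2-methylpropane-1,3-diol | CC(CO)CO | starting material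
2 | 2-methylpropane-1,3-diyl dibutanoate | CCCC(=O)OCC(C)COC(=O)CCC | intermediate
3 | (2R)-3-hydroxy-2-methylpropyl butanoate | CCCC(=O)OC[C@H](C)CO | intermediate
4 | (2S)-3-[(tert-butyldimethylsilyl)oxy]-2-methylpropyl butanoate | CCCC(=O)OC[C@H](C)CO[Si](C)(C)C(C)(C)C | intermediate
5 | (2S)-3-[(tert-butyldimethylsilyl)oxy]-2-methylpropan-1-ol | OC[C@H](C)CO[Si](C)(C)C(C)(C)C | intermediate
6 | (2R)-3-[(tert-butyldimethylsilyl)oxy]-2-methylpropanal | O=C[C@H](C)CO[Si](C)(C)C(C)(C)C | intermediate
7 | tert-butyl{[(2S)-4,4-dibromo-2-methylbut-3-en-1-yl]oxy}dimethylsilane | BrC(Br)=C[C@H](C)CO[Si](C)(C)C(C)(C)C | intermediate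
8 | lithium acetylide: {(3S)-4-[(tert-butyldimethylsilyl)oxy]-3-methylbut-1-yn-1-yl}lithium | [Li]C#C[C@H](C)CO[Si](C)(C)C(C)(C)C | intermediate
9 | tert-butyldimethyl{[(2S)-2-methylpent-3-yn-1-yl]oxy}silane | CC#C[C@H](C)CO[Si](C)(C)C(C)(C)C | intermediate
10 | alkenylzirconocene chloride: chlorobis(cyclopentadienyl)[(2E,4S)-5-[(tert-butyldimethylsilyl)oxy]-4-methylpent-2-en-2-yl]zirconium | C/C(=C\[C@H](C)CO[Si](C)(C)C(C)(C)C)[Zr](Cl)(C1C=CC=C1)C1C=CC=C1 | intermediate
11 | tert-butyl{[(2S,3E)-4-iodo-2-methylpent-3-en-1-yl]oxy}dimethylsilane | C/C(I)=C\[C@H](C)CO[Si](C)(C)C(C)(C)C | intermediate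
12 | 4-bromophenol | Oc1ccc(Br)cc1 | starting material
13 | (4-bromophenoxy)triisopropylsilane | CC(C)[Si](Oc1ccc(Br)cc1)(C(C)C)C(C)C | intermediate
14 | 1,10-dibromodecane | BrCCCCCCCCCCBr | starting material
15 | arylmagnesium bromide: {4-[(triisopropylsilyl)oxy]phenyl}magnesium bromide | CC(C)[Si](Oc1ccc([Mg]Br)cc1)(C(C)C)C(C)C | intermediate
16 | [4-(10-bromodecyl)phenoxy]triisopropylsilane | CC(C)[Si](Oc1ccc(CCCCCCCCCCBr)cc1)(C(C)C)C(C)C | intermediate
17 | 8-bromooct-1-ene | C=CCCCCCCBr | starting material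
18 | oct-7-enylmagnesium bromide | C=CCCCCCC[Mg]Br | intermediate
19 | triisopropyl[4-(octadec-17-en-1-yl)phenoxy]silane | CC(C)[Si](Oc1ccc(CCCCCCCCCCCCCCCCC=C)cc1)(C(C)C)C(C)C | intermediate
20 | B-alkyl-9-BBN adduct: 9-{18-[4-(triisopropylsilyloxy)phenyl]octadecyl}-9-borabicyclo[3.3.1]nonane | CC(C)[Si](Oc1ccc(CCCCCCCCCCCCCCCCCCB2C3CCCC2CCC3)cc1)(C(C)C)C(C)C | intermediate
21 | tert-butyl{[(2S,3E)-2,4-dimethyl-22-{4-[(triisopropylsilyl)oxy]phenyl}docos-3-en-1-yl]oxy}dimethylsilane | C/C(=C\[C@H](C)CO[Si](C)(C)C(C)(C)C)CCCCCCCCCCCCCCCCCCc1ccc(O[Si](C(C)C)(C(C)C)C(C)C)cc1 | intermediate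
22 | (2S,3E)-2,4-dimethyl-22-{4-[(triisopropylsilyl)oxy]phenyl}docos-3-en-1-ol | C/C(=C\[C@H](C)CO)CCCCCCCCCCCCCCCCCCc1ccc(O[Si](C(C)C)(C(C)C)C(C)C)cc1 | intermediate
23 | (2S,3E)-2,4-dimethyl-22-{4-[(triisopropylsilyl)oxy]phenyl}docos-3-enal | C/C(=C\[C@H](C)C=O)CCCCCCCCCCCCCCCCCCc1ccc(O[Si](C(C)C)(C(C)C)C(C)C)cc1 | intermediate
24 | (2S,3E)-2,4-dimethyl-22-{4-[(triisopropylsilyl)oxy]phenyl}docos-3-enoic acid | C/C(=C\[C@H](C)C(=O)O)CCCCCCCCCCCCCCCCCCc1ccc(O[Si](C(C)C)(C(C)C)C(C)C)cc1 | intermediate
25 | (2S,3E)-22-(4-hydroxyphenyl)-2,4-dimethyldocos-3-enoic acid | C/C(=C\[C@H](C)C(=O)O)CCCCCCCCCCCCCCCCCCc1ccc(O)cc1 | target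

**Step count and risks**

Total: 16 steps. Longest linear sequence: 13 steps (steps 1–8, then 12–16); the aryl-alkene branch (steps 9–11) joins at step 12.

The three steps most likely to fail:

Step 2 (ee or yield of the enzymatic hydrolysis, or the wrong enantiopreference). The fallback sets out from 1 and comes back at 5. The same lipase is used in the acylation mode: with vinyl acetate in t-BuOMe it acetylates the pro-S hydroxymethyl arm of 1 to give (2S)-3-hydroxy-2-methylpropyl acetate F1, with a little diacetate allowed to form to raise the ee. Because the acyl group now sits on the arm that must become C1, a protecting-group relay follows. 4-Methoxybenzyl trichloroacetimidate with catalytic pyridinium p-toluenesulfonate gives (2S)-3-[(4-methoxybenzyl)oxy]-2-methylpropyl acetate F2. K2CO3 in MeOH gives (2R)-3-[(4-methoxybenzyl)oxy]-2-methylpropan-1-ol F3, whose benzyl-type ether cannot migrate. TBSCl and imidazole give tert-butyl{(2S)-3-[(4-methoxybenzyl)oxy]-2-methylpropoxy}dimethylsilane F4, and DDQ in CH2Cl2/pH 7 buffer removes the 4-methoxybenzyl group to deliver 5.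

Step 8 (regioselectivity of the hydrozirconation). The fallback sets out from 7 and comes back at 21. The 1,1-dibromoalkene 7 is coupled with the alkylborane 20 (made from 19 as in step 12) using PdCl2(DPEphos) (DPEphos = bis[2-(diphenylphosphino)phenyl] ether) and aqueous K3PO4 in THF. The coupling occurs selectively at the bromine trans to the branched substituent and gives tert-butyl{[(2S,3Z)-4-bromo-2-methyl-22-{4-[(triisopropylsilyl)oxy]phenyl}docos-3-en-1-yl]oxy}dimethylsilane F5. A Negishi methylation of the remaining C–Br bond with retention (MeZnCl, Pd(P(t-Bu)3)2, THF) then gives 21, so that steps 7, 8 and 12 are bypassed.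

Step 12 (slow coupling of the hindered iodide, or loss of the aryl silyl ether in aqueous base). The fallback sets out from 19 and comes back at 21. Hydroboration–oxidation of 19 (9-BBN, then NaBO3·4H2O) gives 18-{4-[(triisopropylsilyl)oxy]phenyl}octadecan-1-ol F6. Appel iodination (I2, PPh3, imidazole) gives [4-(18-iodooctadecyl)phenoxy]triisopropylsilane F7. Zinc insertion (Zn dust, LiCl, THF, 40 °C) gives (18-{4-[(triisopropylsilyl)oxy]phenyl}octadecyl)zinc iodide F8, and a base-free Negishi coupling with 11 (Pd(dppf)Cl2, THF/N,N-dimethylacetamide, rt) gives 21.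

**Further compounds**
F1 | step 2 | (2S)-3-hydroxy-2-methylpropyl acetate | OC[C@H](C)COC(C)=O
F2 | step 2 | (2S)-3-[(4-methoxybenzyl)oxy]-2-methylpropyl acetate | COc1ccc(COC[C@H](C)COC(C)=O)cc1
F3 | step 2 | (2R)-3-[(4-methoxybenzyl)oxy]-2-methylpropan-1-ol | COc1ccc(COC[C@H](C)CO)cc1
F4 | step 2 | tert-butyl{(2S)-3-[(4-methoxybenzyl)oxy]-2-methylpropoxy}dimethylsilane | COc1ccc(COC[C@H](C)CO[Si](C)(C)C(C)(C)C)cc1
F5 | step 8 | tert-butyl{[(2S,3Z)-4-bromo-2-methyl-22-{4-[(triisopropylsilyl)oxy]phenyl}docos-3-en-1-yl]oxy}dimethylsilane | Br/C(=C\[C@H](C)CO[Si](C)(C)C(C)(C)C)CCCCCCCCCCCCCCCCCCc1ccc(O[Si](C(C)C)(C(C)C)C(C)C)cc1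
F6 | step 12 | 18-{4-[(triisopropylsilyl)oxy]phenyl}octadecan-1-ol | OCCCCCCCCCCCCCCCCCCc1ccc(O[Si](C(C)C)(C(C)C)C(C)C)cc1
F7 | step 12 | [4-(18-iodooctadecyl)phenoxy]triisopropylsilane | ICCCCCCCCCCCCCCCCCCc1ccc(O[Si](C(C)C)(C(C)C)C(C)C)cc1
F8 | step 12 | (18-{4-[(triisopropylsilyl)oxy]phenyl}octadecyl)zinc iodide | I[Zn]CCCCCCCCCCCCCCCCCCc1ccc(O[Si](C(C)C)(C(C)C)C(C)C)cc1
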